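Time is the first setting you would turn on the new flasks, oak to elm, so ask whether the earlier runs still move at 5.0 d.

| flask | L | remark | time |
|---|---|---|---|
| south-west | 0.047 M | run made earlier |  |
| north | 0.22 M | run made earlier |  |
| east | 0.95 M | run made earlier |  |
| oak | 0.050 M |  | 5.0 d |
| cedar | 0.10 M |  | 5.0 d |
| birch | 0.20 M |  | 5.0 d |
| alder | 0.40 M |  | 5.0 d |
| elm | 0.80 M |  | 5.0 d |

| run | time / d | D / % | L / % |
|---|---|---|---|
| south-west | 1.04 | 27.5 | 34.8 |
| south-west | 2.08 | 32.6 | 32.9 |
| south-west | 3.00 | 33.9 | 31.8 |
| south-west | 4.00 | 34.5 | 31.0 |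
| south-west | 5.00 | 34.4 | 31.0 |
| north | 1.04 | 57.2 | 19.3 |
| north | 2.08 | 74.5 | 12.2 |
| north | 3.00 | 81.4 | 8.8 |
| north | 4.00 | 84.4 | 6.8 |
| north | 5.00 | 84.9 | 7.3 |
| east | 0.417 | 38.4 | 28.4 |
| east | 1.25 | 69.9 | 12.7 |
| east | 2.50 | 87.3 | 5.3 |
| east | 4.00 | 95.6 | 3.6 |
| east | 5.00 | 95.8 | 2.2 |

(standard deviation of a reading: 0.5 percentage points)

- the analysis behind the earlier runs scatters by 0.5 percentage points, standard deviation
- a reading or a percentage of D counts all its forms, free or not
- "hardly changes" means that all values lie within two and a half points (for a concentration: within two and a half percent of the largest)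

- amount of D at the end, in percent of the L charged for oak, cedar, birch, alder, elm, in this order
- how that number moves from the first to the last of them (falls, then rises / rises, then falls / hardly changes / falls all the way / rises all the way)

1. Time. By hand, a longer run gives more D. Near the end the readings say little of that: from 4.00 d to 5.00 d, D moves by 0.5 percentage points in the north run and 0.2 points in the east run, against a scatter of 0.5 points. So treat 5.0 d as the level.

2. Charge. By hand, if D were a fixed share of the charge, the row would stay flat. But D ends at 34.4 % in the south-west run and 95.8 % in the east run.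

3. Look for what nearly stays put instead. Take the charge c_L times the share that is not D at 5.00 d: the south-west run gives 0.0308 M, the north run 0.0332 M and the east run 0.0399 M, while the charge grows by a factor of 20.2. Call this the rest, c_rest, the molar amount of the charge that has not become D at the level. Freeze it at the south-west value, because the same scatter weighs less in molar terms on the smaller charge.

4. The share of D is then 1 − c_rest/c_L, one division per flask. My reckoning gives 38.3 %, 69.2 %, 84.6 %, 92.3 % and 96.1 %, rising from oak to elm, as a frozen rest is a smaller share of a larger charge.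

The forecast reads 37 %, 68 %, 84 %, 91.5 % and 95.5 %, rises all the way, on the ground that “everything above that ends up as D”. Mine stands 1.3 points above it at oak and 0.65 points above it at elm.

The flasks give 38.7 %, 68.9 %, 84.0 %, 91.5 % and 95.3 %: rises all the way.

    L ⇌ Z (K = 0.870, k = 0.00490 min⁻¹)
    Z ⇌ Q (K = 0.240, k = 6.70 × 10⁻⁴ min⁻¹)
    L ⇌ D (K = 0.320, k = 0.00170 min⁻¹)
    G ⇌ D, rate k4*(cs4 - [D]) while solid is left; crystals form when [D] > cs4 (solubility = 4.70 mM, k = 0.0340 min⁻¹)

In oak, the path from L to Z had half of its turnover up to the asked time done by 0.690 h, and the loss of D from solution into crystals G had half of its turnover up to the asked time done by 0.614 d and 92 % by 2.50 d. The rest of oak, the L, Z and Q standing at 5.00 d, comes to 0.0307 M, beside the frozen 0.0308 M. Elm holds a rest of 0.0376 M at 5.00 d, and 0.0305 M at 50.0 d.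

(The readings are calculated on assumed constants, noise included.)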